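**Assumption (one line):** the phenols are carried as benzyl ethers and removed in the last step. The target is the C2-symmetric all-trans 2,5-diaryl-3,4-bis(hydroxymethyl)tetrahydrofuran, (2R,3S,4S,5R) by CIP, exactly as the SMILES encodes it.

## Retrosynthetic overview
1. Neoolivil ⇒ acid-mediated 7,7′-cyclodehydration of a 9,9′-protected tetraol (the only ring of the target, formed last). The benzylic centres equilibrate to the all-trans THF, so only C8/C8′ must be set beforehand.
2. Tetraol ⇒ LiAlH4 reduction of the C2-symmetric cis-fused bis-γ-butyrolactone (furo[3,4-c]furan-1,4-dione).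
3. Key step: the bis-lactone ⇐ succinyl bis-(R)-benzyl-oxazolidinone + 2 ArCHO. A double Evans syn-aldol is followed by double lactonisation, which releases the auxiliaries. Two rings and four stereocentres form in one operation.
4. Ring order: the two γ-lactones first (temporary, one operation), then the THF.

## Forward route

**Step 1**
Reactants: **1** succinyl chloride; **2** (R)-4-benzyl-1,3-oxazolidin-2-one (2.1 equiv)
Product: **3** 1,4-bis[(4R)-4-benzyl-2-oxo-oxazolidin-3-yl]butane-1,4-dione
Conditions: **2**, n-BuLi, THF, –78 °C; then **1**, –78 °C → rt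
Reagents that add atoms: none
Why: N-acylation of the lithiated oxazolidinone with the diacid chloride. The (R)-auxiliary is chosen because it delivers the C8 configuration of the target.

**Step 2 (key step)**
Reactants: **3**; **4** 4-(benzyloxy)-3-methoxybenzaldehyde (2.4 equiv)
Product: **5** (3R,3aR,6R,6aR)-3,6-bis[4-(benzyloxy)-3-methoxyphenyl]tetrahydrofuro[3,4-c]furan-1,4-dione
Conditions: (i) Bu2BOTf (2.4 equiv), iPr2NEt, CH2Cl2, –78 → 0 °C; (ii) **4**, –78 → 0 °C; (iii) pH 7 buffer/MeOH/30% H2O2, 0 °C; (iv) crude bis-aldol, DBU (10 mol%), CH2Cl2, rt. The auxiliary **2** is recovered.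
Reagents that add atoms: none
Why: Proposed new method: both imides are converted to Z-boron enolates, and each adds to an aldehyde through a Zimmerman–Traxler chair. The (R)-auxiliary sets C8/C8′, and the two halves act independently, so the product is C2-symmetric (dl). The syn-aldol alkoxides are γ to the opposite acyl imide, so they lactonise 5-exo and expel the auxiliary. The cis-fused bis-lactone is the only geometrically possible ring-closure of the dl configuration, and it places both aryls exo. The closest known reactions are the Evans syn-aldol of N-acyl oxazolidinones and lactonisation of γ-hydroxy imides; using a bis-imide for a double aldol–double lactonisation is not established.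

**Step 3**
Reactants: **5**
Product: **6** (2S,3S)-2,3-bis{(R)-[4-(benzyloxy)-3-methoxyphenyl](hydroxy)methyl}butane-1,4-diol
Conditions: LiAlH4 (6 equiv), THF, 0 °C → rt; Fieser work-up
Reagents that add atoms: none
Why: Hydride reduction of both lactones to the primary alcohols and the benzylic alcohols. No stereocentre is touched, and the benzyl ethers survive.

**Step 4**
Reactants: **6**; **7** tert-butyldiphenylsilyl chloride (2.2 equiv)
Product: **8** (2S,3S)-1,4-bis(TBDPSO)-2,3-bis{(R)-[4-(benzyloxy)-3-methoxyphenyl](hydroxy)methyl}butane
Conditions: **7**, imidazole, DMF, 0 °C → rt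
Reagents that add atoms: TBDPSCl, CC(C)(C)[Si](Cl)(c1ccccc1)c1ccccc1
Why: Bulky silyl chloride silylates only the primary hydroxyls. This blocks O-9/O-9′, which would otherwise close the 7,9′-THF rings of a furofuran.

**Step 5**
Reactants: **8**
Product: **9** (2R,3S,4S,5R)-2,5-bis[4-(benzyloxy)-3-methoxyphenyl]-3,4-bis[(TBDPSO)methyl]tetrahydrofuran
Conditions: TsOH·H2O (5 mol%), CH2Cl2, 4 Å MS, 0 → 25 °C
Reagents that add atoms: none
Why: Acid-catalysed cyclodehydration of a 1,4-diol through a p-alkoxybenzylic cation (SN1 etherification). The benzylic stereocentres equilibrate, C8/C8′ are untouched, and the all-trans (2,3-, 3,4-, 4,5-trans) THF is the thermodynamic minimum, giving the C2-symmetric ring.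

**Step 6**
Reactants: **9**
Product: **10** (2R,3S,4S,5R)-2,5-bis[4-(benzyloxy)-3-methoxyphenyl]tetrahydrofuran-3,4-diyldimethanol
Conditions: TBAF, AcOH, THF, 25 °C
Reagents that add atoms: none
Why: Fluoride-mediated desilylation of the primary silyl ethers; the benzyl ethers and the THF are untouched.

**Step 7**
Reactants: **10**
Product: **11** (+)-neoolivil
Conditions: H2 (1 atm), 10% Pd/C, EtOAc/MeOH 1:1, 25 °C, 1–2 h
Reagents that add atoms: none
Why: Hydrogenolytic O-debenzylation of the aryl benzyl ethers (the standard final step in pinoresinol-type lignans). The stereocentres are not affected.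

## Checks
- **Target match:** **11** is a THF with C7/C7′ bearing 4-hydroxy-3-methoxyphenyl and C8/C8′ bearing CH2OH. The configuration is all-trans and C2-symmetric; C8/C8′ are S and C7/C7′ are R, as in the given SMILES.
- **Atom balance:** C24H24N2O6 (**3**) + 2 C15H14O3 (**4**) → C34H30O8 (**5**) + 2 auxiliary (**2**). The later formulae run C34H38O8 (**6**), C66H74O8Si2 (**8**), C66H72O7Si2 (**9**), C34H36O7 (**10**) and C20H24O7 (**11**, neoolivil).
- **Stereocentres:** C8/C8′ are set in step 2 and never touched again. C7/C7′ come from the aldol (syn, already the target arrangement) and are re-set thermodynamically in step 5; steps 6 and 7 do not touch them.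
- **Functional groups:** the Bn and TBDPS groups survive steps 2–5 as needed, and the free benzylic OH groups are the ring-closing nucleophiles in step 5.

## Compound list
1 | succinyl chloride | ClC(=O)CCC(=O)Cl | starting material
2 | (R)-4-benzyl-1,3-oxazolidin-2-one | O=C1OC[C@@H](Cc2ccccc2)N1 | starting material
3 | bis-imide | O=C1OC[C@@H](Cc2ccccc2)N1C(=O)CCC(=O)N1[C@H](Cc2ccccc2)COC1=O | intermediate
4 | 4-(benzyloxy)-3-methoxybenzaldehyde | COc1cc(C=O)ccc1OCc1ccccc1 | starting material
5 | C2-symmetric bis-lactone | O=C1O[C@@H](c3ccc(OCc4ccccc4)c(OC)c3)[C@@H]2C(=O)O[C@@H](c3ccc(OCc4ccccc4)c(OC)c3)[C@H]12 | intermediate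
6 | tetraol | OC[C@@H]([C@@H](O)c1ccc(OCc2ccccc2)c(OC)c1)[C@@H](CO)[C@@H](O)c1ccc(OCc2ccccc2)c(OC)c1 | intermediate
7 | TBDPSCl | CC(C)(C)[Si](Cl)(c1ccccc1)c1ccccc1 | starting material
8 | bis-TBDPS diol | CC(C)(C)[Si](c1ccccc1)(c1ccccc1)OC[C@@H]([C@@H](O)c1ccc(OCc2ccccc2)c(OC)c1)[C@@H](CO[Si](c1ccccc1)(c1ccccc1)C(C)(C)C)[C@@H](O)c1ccc(OCc2ccccc2)c(OC)c1 | intermediate
9 | THF bis-silyl ether | COc1cc([C@@H]2O[C@@H](c3ccc(OCc4ccccc4)c(OC)c3)[C@H](CO[Si](c3ccccc3)(c3ccccc3)C(C)(C)C)[C@H]2CO[Si](c3ccccc3)(c3ccccc3)C(C)(C)C)ccc1OCc1ccccc1 | intermediate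
10 | THF diol, bis-OBn | COc1cc([C@@H]2O[C@@H](c3ccc(OCc4ccccc4)c(OC)c3)[C@H](CO)[C@H]2CO)ccc1OCc1ccccc1 | intermediate
11 | (+)-neoolivil | COc1cc([C@@H]2O[C@@H](c3ccc(O)c(OC)c3)[C@H](CO)[C@H]2CO)ccc1O | target

## Totals
Total steps: 7. Longest linear sequence: 7 steps, starting from commercial **1**, **2** and **4**.

## Three steps most likely to fail
1. **Step 2 (double bis-enolisation and aldol).** The second enolisation or aldol may stall, or the dr may erode. *Fallback (different approach):* build the bis-lactone stepwise. First run an Evans aldol–lactonisation on the mono-imide/methyl succinate to give a paraconic-type lactone. Then run a second aldol on its enolate, which lactonises onto the remaining imide.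
2. **Step 5 (cationic cyclodehydration).** Risks are incomplete stereoconvergence, aryltetralin formation, and 7,9′-closure through silyl-ether participation. *Fallback (stereospecific, no free cation):* mono-invert one benzylic OH of **8** by Mitsunobu with p-nitrobenzoic acid (statistical desymmetrisation) and hydrolyse the ester. Then close the ring by Mitsunobu cyclisation, in which the retained syn-OH displaces the inverted carbinol with inversion, giving the all-trans THF.
3. **Step 7 (hydrogenolysis).** The benzylic THF C–O bond may be cleaved along with the aryl benzyl ethers. *Fallback (different protecting-group strategy):* start from 4-allyloxy-3-methoxybenzaldehyde in place of **4**, and remove the allyl ethers at the end with Pd(PPh3)4/PhSiH3, so no hydrogenolysis conditions are needed.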